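The lactone is numbered from its carbonyl (C1) to the methyl (C22). The oxocenone ring (O, C1–C7) is cut back by a Baeyer–Villiger step to a 2-cyclopropylcyclohept-4-enone, whose C3–C4=C5–C6 unit is a buta-1,3-diene in disguise and whose C2–C1–C7 unit is a vinylcarbenoid. The key step, a rhodium-catalysed tandem cyclopropanation/Cope rearrangement of butadiene with a siloxyvinyldiazoacetate that already carries the trans-cyclopropane (C8–C10), forms C2–C3 and C6–C7 in one operation through a divinylcyclopropane whose C2–C4 bond is not in the target, sets C7 and fixes the Z-C4=C5 olefin. The C12–C22 chain is then added to a C11 aldehyde as an alkenylzinc.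

Key step: step 9

Assumption: the hand of the rhodium catalyst in step 9 is assigned by analogy with related donor/acceptor carbenoids and is not certain; should cyclopropanation occur on the other face, Rh2(R-PTAD)4 is used in its place.

**Fragment 1 (C1–C11, steps 1–13)**

Step 1
Reactants: 1 prop-2-yn-1-ol; 2 allyl bromide
Product: 3 hex-5-en-2-yn-1-ol
Conditions: CuI (cat.), K2CO3, NaI, DMF, rt
Reagents that add atoms: none
Why: Copper-acetylide allylation of the terminal alkyne (Cu-catalysed sp–sp3 coupling) should give the skipped enyne without protection of the alcohol.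

Step 2
Reactants: 3 hex-5-en-2-yn-1-ol
Product: 4 (2E)-hexa-2,5-dien-1-ol
Conditions: LiAlH4, THF, 0 °C to reflux; aqueous NaOH work-up
Reagents that add atoms: none
Why: Hydroxyl-directed trans-hydroalumination of the propargylic alcohol should give only the E-allylic alcohol and leave the isolated terminal olefin untouched.

Step 3
Reactants: 4 (2E)-hexa-2,5-dien-1-ol
Product: 5 [(1R,2R)-2-(prop-2-en-1-yl)cyclopropyl]methanol
Conditions: Et2Zn, CH2I2, DME, (4S,5S)-2-butyl-N,N,N',N'-tetramethyl-1,3,2-dioxaborolane-4,5-dicarboxamide (1.2 equiv), CH2Cl2, −10 °C to rt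
Reagents that add atoms: diiodomethane ICI
Why: In this dioxaborolane-mediated asymmetric Simmons–Smith cyclopropanation the zinc alkoxide delivers CH2 only to the allylic olefin, the E-geometry gives the trans ring, and the (4S,5S)-ligand sets both ring centres (C8 and C10 of the target).

Step 4
Reactants: 5 [(1R,2R)-2-(prop-2-en-1-yl)cyclopropyl]methanol
Product: 6 tert-butyl{[(1R,2R)-2-(prop-2-en-1-yl)cyclopropyl]methoxy}diphenylsilane
Conditions: TBDPSCl, imidazole, DMF, rt
Reagents that add atoms: tert-butyl(chloro)diphenylsilane CC(C)(C)[Si](Cl)(c1ccccc1)c1ccccc1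
Why: Silylation of the primary alcohol gives an ether that should survive the acid, Lewis-acid and carbenoid steps up to step 12.

Step 5
Reactants: 6 tert-butyl{[(1R,2R)-2-(prop-2-en-1-yl)cyclopropyl]methoxy}diphenylsilane
Product: 7 2-[(1S,2R)-2-{[(tert-butyldiphenylsilyl)oxy]methyl}cyclopropyl]acetic acid
Conditions: RuCl3·xH2O (cat.), NaIO4, CCl4/MeCN/H2O, rt
Reagents that add atoms: sodium periodate [Na+].[O-]I(=O)(=O)=O; water O
Why: Oxidative cleavage of the terminal olefin by RuO4 formed in situ should give the acid with loss of the terminal carbon, the cyclopropane and silyl ether being inert.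

Step 6
Reactants: 7 2-[(1S,2R)-2-{[(tert-butyldiphenylsilyl)oxy]methyl}cyclopropyl]acetic acid; 8 potassium methyl malonate
Product: 10 methyl 4-[(1S,2R)-2-{[(tert-butyldiphenylsilyl)oxy]methyl}cyclopropyl]-3-oxobutanoate, via acyl imidazole 9 (not isolated)
Conditions: CDI, THF, rt; then 8, MgCl2, Et3N, MeCN, rt to 40 °C; aqueous HCl work-up
Reagents that add atoms: none
Why: Masamune–Brooks C-acylation of the magnesium malonate by the acyl imidazole followed by decarboxylation gives the β-keto ester (C2 and the ester carbon come from 8).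

Step 7
Reactants: 10 methyl 4-[(1S,2R)-2-{[(tert-butyldiphenylsilyl)oxy]methyl}cyclopropyl]-3-oxobutanoate
Product: 11 methyl 4-[(1S,2R)-2-{[(tert-butyldiphenylsilyl)oxy]methyl}cyclopropyl]-2-diazo-3-oxobutanoate
Conditions: 4-acetamidobenzenesulfonyl azide, Et3N, MeCN, 0 °C to rt
Reagents that add atoms: 4-acetamidobenzenesulfonyl azide CC(=O)Nc1ccc(cc1)S(=O)(=O)N=[N+]=[N-]
Why: Regitz diazo transfer to the doubly activated methylene is reliable for β-keto esters.

Step 8
Reactants: 11 methyl 4-[(1S,2R)-2-{[(tert-butyldiphenylsilyl)oxy]methyl}cyclopropyl]-2-diazo-3-oxobutanoate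
Product: 12 methyl (3Z)-3-[(tert-butyldimethylsilyl)oxy]-4-[(1R,2R)-2-{[(tert-butyldiphenylsilyl)oxy]methyl}cyclopropyl]-2-diazobut-3-enoate
Conditions: TBSOTf, Et3N, CH2Cl2, 0 °C
Reagents that add atoms: tert-butyldimethylsilyl triflate CC(C)(C)[Si](C)(C)OS(=O)(=O)C(F)(F)F
Why: Soft enolisation and O-silylation of the diazo ketone should give the Z-enol ether (cyclopropyl anti to the diazo carbon), the geometry that places the cyclopropyl group outward in the later Cope transition state.

Step 9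
Reactants: 12 methyl (3Z)-3-[(tert-butyldimethylsilyl)oxy]-4-[(1R,2R)-2-{[(tert-butyldiphenylsilyl)oxy]methyl}cyclopropyl]-2-diazobut-3-enoate; 13 buta-1,3-diene
Product: 15 methyl (3R,5Z)-2-[(tert-butyldimethylsilyl)oxy]-3-[(1R,2R)-2-{[(tert-butyldiphenylsilyl)oxy]methyl}cyclopropyl]cyclohepta-1,5-diene-1-carboxylate, via cis-divinylcyclopropane 14 (not isolated)
Conditions: dirhodium tetrakis[(S)-(1-adamantyl)(phthalimido)acetate], Rh2(S-PTAD)4 (1 mol %), 13 (large excess), hexanes, −20 °C to rt, slow addition of 12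
Reagents that add atoms: none
Why: Loss of N2 from 12 at the dirhodium tetracarboxylate gives a donor/acceptor vinylcarbenoid that cyclopropanates one double bond of butadiene (forming C2–C3 and the temporary C2–C4 bond) to the cis-divinylcyclopropane 14, which undergoes a [3,3]-sigmatropic (Cope) shift below room temperature, forming C6–C7 and breaking C2–C4. The closest known reaction type is the tandem cyclopropanation/Cope rearrangement of rhodium vinylcarbenoids with 1,3-dienes, a formal [4+3] cycloaddition. The three-membered ring closes by concerted [2+1] carbene transfer and the seven-membered ring by the [3,3] shift through a boat transition state, which is why both ring olefins (C4=C5 and the C1=C2 enol ether) must come out Z. C7 is the only new stereocentre that survives: the chiral catalyst selects the face of the carbenoid in the cyclopropanation, and the boat geometry with the cyclopropyl group on the outward position of the enol ether transmits that choice to C7. The step needs chemoselectivity for the diene (secured by the large excess of butadiene and slow addition of 12), cis-selectivity in the cyclopropanation (inherent to donor/acceptor carbenoids, the alkene substituent ending up syn to the vinyl donor) and catalyst-over-substrate control (the resident cyclopropane centres are three bonds from the carbenoid carbon).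

Step 10
Reactants: 15 methyl (3R,5Z)-2-[(tert-butyldimethylsilyl)oxy]-3-[(1R,2R)-2-{[(tert-butyldiphenylsilyl)oxy]methyl}cyclopropyl]cyclohepta-1,5-diene-1-carboxylate
Product: 17 (2R,4Z)-2-[(1R,2R)-2-{[(tert-butyldiphenylsilyl)oxy]methyl}cyclopropyl]cyclohept-4-en-1-one, via β-keto ester 16 (not isolated)
Conditions: HCl (1 M), THF, 0 °C; then LiCl, H2O, DMSO, 130 °C
Reagents that add atoms: none
Why: Hydrolysis of the silyl enol ether followed by Krapcho dealkoxycarbonylation runs under near-neutral conditions in which the β-keto ester enolises toward C2, so the C7 configuration should be retained.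

Step 11
Reactants: 17 (2R,4Z)-2-[(1R,2R)-2-{[(tert-butyldiphenylsilyl)oxy]methyl}cyclopropyl]cyclohept-4-en-1-one
Product: 18 (5Z,8R)-8-[(1R,2R)-2-{[(tert-butyldiphenylsilyl)oxy]methyl}cyclopropyl]-3,4,7,8-tetrahydro-2H-oxocin-2-one
Conditions: bis(trimethylsilyl) peroxide, TMSOTf (cat.), CH2Cl2, −78 to −40 °C
Reagents that add atoms: bis(trimethylsilyl) peroxide C[Si](C)(C)OO[Si](C)(C)C
Why: In this Baeyer–Villiger oxidation the secondary, cyclopropyl-bearing C7 should migrate in preference to the primary C2 with retention of configuration, and the silyl peroxide reagent is chosen because it does not epoxidise olefins.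

Step 12
Reactants: 18 (5Z,8R)-8-[(1R,2R)-2-{[(tert-butyldiphenylsilyl)oxy]methyl}cyclopropyl]-3,4,7,8-tetrahydro-2H-oxocin-2-one
Product: 19 (5Z,8R)-8-[(1R,2R)-2-(hydroxymethyl)cyclopropyl]-3,4,7,8-tetrahydro-2H-oxocin-2-one
Conditions: TBAF, AcOH, THF, rt
Reagents that add atoms: none
Why: Buffered fluoride desilylation should free the primary alcohol without opening the eight-membered lactone.

Step 13
Reactants: 19 (5Z,8R)-8-[(1R,2R)-2-(hydroxymethyl)cyclopropyl]-3,4,7,8-tetrahydro-2H-oxocin-2-one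
Product: 20 (1R,2R)-2-[(2R,4Z)-8-oxo-3,6,7,8-tetrahydro-2H-oxocin-2-yl]cyclopropane-1-carbaldehyde
Conditions: Dess–Martin periodinane, NaHCO3, CH2Cl2, 0 °C to rt
Reagents that add atoms: none
Why: Dess–Martin oxidation gives the cyclopropanecarbaldehyde, which is not readily enolised and should therefore keep its trans configuration.

**Fragment 2 (C12–C22, steps 14–17)**

Step 14
Reactants: 21 (3Z,6Z)-nona-3,6-dien-1-ol
Product: 22 (3Z,6Z)-nona-3,6-dienal
Conditions: Dess–Martin periodinane, NaHCO3, CH2Cl2, 0 °C; used at once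
Reagents that add atoms: none
Why: Buffered Dess–Martin oxidation should give the β,γ-unsaturated aldehyde without migration of the Z-olefin into conjugation, provided the aldehyde is used directly.

Step 15
Reactants: 22 (3Z,6Z)-nona-3,6-dienal; 23 ethynyltrimethylsilane
Product: 25 (3S,5Z,8Z)-1-(trimethylsilyl)undeca-5,8-dien-1-yn-3-ol, via alkynyl(ethyl)zinc 24 (not isolated)
Conditions: 23, Et2Zn, HMPA, CH2Cl2, rt; then (R)-BINOL (cat.), Ti(OiPr)4; then 22, rt; aqueous NH4Cl
Reagents that add atoms: none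
Why: BINOL/Ti(OiPr)4-catalysed asymmetric alkynylzinc addition to the aldehyde proceeds without amine base, and (R)-BINOL is expected to deliver the 14S carbinol (the mirror of the sense known for (S)-BINOL).

Step 16
Reactants: 25 (3S,5Z,8Z)-1-(trimethylsilyl)undeca-5,8-dien-1-yn-3-ol
Product: 26 (3S,5Z,8Z)-undeca-5,8-dien-1-yn-3-ol
Conditions: K2CO3 (cat.), MeOH, rt
Reagents that add atoms: none
Why: Methanolysis of the C(sp)–Si bond frees the terminal alkyne without touching the carbinol centre or the skipped diene.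

Step 17
Reactants: 26 (3S,5Z,8Z)-undeca-5,8-dien-1-yn-3-ol
Product: 27 tert-butyldimethyl{[(3S,5Z,8Z)-undeca-5,8-dien-1-yn-3-yl]oxy}silane
Conditions: TBSCl, imidazole, DMF, rt
Reagents that add atoms: tert-butyl(chloro)dimethylsilane CC(C)(C)[Si](C)(C)Cl
Why: Silylation masks the C14 hydroxyl so that the hydrometallation in step 18 consumes no hydride.

**Coupling and deprotection (steps 18–19)**

Step 18
Reactants: 27 tert-butyldimethyl{[(3S,5Z,8Z)-undeca-5,8-dien-1-yn-3-yl]oxy}silane; 20 (1R,2R)-2-[(2R,4Z)-8-oxo-3,6,7,8-tetrahydro-2H-oxocin-2-yl]cyclopropane-1-carbaldehyde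
Product: 30 (5Z,8R)-8-{(1R,2R)-2-[(1R,2E,4S,6Z,9Z)-4-[(tert-butyldimethylsilyl)oxy]-1-hydroxydodeca-2,6,9-trien-1-yl]cyclopropyl}-3,4,7,8-tetrahydro-2H-oxocin-2-one, via alkenylborane 28 (not isolated), via alkenylzinc 29 (not isolated)
Conditions: 27, Cy2BH, toluene, 0 °C to rt; Me2Zn, −78 °C; (2R)-(+)-3-exo-morpholinoisoborneol [(+)-MIB, 10 mol %], then 20, −20 to 0 °C; aqueous NH4Cl
Reagents that add atoms: none
Why: Syn-hydroboration of the terminal alkyne, boron-to-zinc exchange and amino-alcohol-catalysed 1,2-addition of the (E)-alkenylzinc form C11–C12 with the E-olefin, (+)-MIB being expected to direct attack to the aldehyde face that gives 11R (the mirror of the known sense of (−)-MIB) while the lactone is inert to organozinc reagents.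

Step 19
Reactants: 30 (5Z,8R)-8-{(1R,2R)-2-[(1R,2E,4S,6Z,9Z)-4-[(tert-butyldimethylsilyl)oxy]-1-hydroxydodeca-2,6,9-trien-1-yl]cyclopropyl}-3,4,7,8-tetrahydro-2H-oxocin-2-one
Product: 31 (5Z,8R)-8-{(1R,2R)-2-[(1R,2E,4S,6Z,9Z)-1,4-dihydroxydodeca-2,6,9-trien-1-yl]cyclopropyl}-3,4,7,8-tetrahydro-2H-oxocin-2-one
Conditions: TBAF, AcOH, THF, 0 °C to rt
Reagents that add atoms: none
Why: Buffered fluoride desilylation avoids acid, which the allylic cyclopropylcarbinyl alcohol at C11 would not tolerate, and should leave the lactone closed.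

**Compound list**

1 | prop-2-yn-1-ol | OCC#C | starting material
2 | allyl bromide | C=CCBr | starting material
3 | hex-5-en-2-yn-1-ol | OCC#CCC=C | intermediate
4 | (2E)-hexa-2,5-dien-1-ol | OC/C=C/CC=C | intermediate
5 | [(1R,2R)-2-(prop-2-en-1-yl)cyclopropyl]methanol | OC[C@@H]1C[C@H]1CC=C | intermediate
6 | tert-butyl{[(1R,2R)-2-(prop-2-en-1-yl)cyclopropyl]methoxy}diphenylsilane | CC(C)(C)[Si](c1ccccc1)(c1ccccc1)OC[C@@H]1C[C@H]1CC=C | intermediate
7 | 2-[(1S,2R)-2-{[(tert-butyldiphenylsilyl)oxy]methyl}cyclopropyl]acetic acid | CC(C)(C)[Si](c1ccccc1)(c1ccccc1)OC[C@@H]1C[C@H]1CC(=O)O | intermediate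
8 | potassium methyl malonate | COC(=O)CC(=O)[O-].[K+] | starting material
9 | 1-acylimidazole of acid 7 | CC(C)(C)[Si](c1ccccc1)(c1ccccc1)OC[C@@H]1C[C@H]1CC(=O)n1ccnc1 | intermediate
10 | methyl 4-[(1S,2R)-2-{[(tert-butyldiphenylsilyl)oxy]methyl}cyclopropyl]-3-oxobutanoate | CC(C)(C)[Si](c1ccccc1)(c1ccccc1)OC[C@@H]1C[C@H]1CC(=O)CC(=O)OC | intermediate
11 | methyl 4-[(1S,2R)-2-{[(tert-butyldiphenylsilyl)oxy]methyl}cyclopropyl]-2-diazo-3-oxobutanoate | CC(C)(C)[Si](c1ccccc1)(c1ccccc1)OC[C@@H]1C[C@H]1CC(=O)C(=[N+]=[N-])C(=O)OC | intermediate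
12 | methyl (3Z)-3-[(tert-butyldimethylsilyl)oxy]-4-[(1R,2R)-2-{[(tert-butyldiphenylsilyl)oxy]methyl}cyclopropyl]-2-diazobut-3-enoate | CC(C)(C)[Si](c1ccccc1)(c1ccccc1)OC[C@@H]1C[C@H]1/C=C(\O[Si](C)(C)C(C)(C)C)C(=[N+]=[N-])C(=O)OC | intermediate
13 | buta-1,3-diene | C=CC=C | starting material
14 | methyl (1R,2S)-1-{(1Z)-1-[(tert-butyldimethylsilyl)oxy]-2-[(1R,2R)-2-{[(tert-butyldiphenylsilyl)oxy]methyl}cyclopropyl]ethenyl}-2-ethenylcyclopropane-1-carboxylate | COC(=O)[C@]1(/C(O[Si](C)(C)C(C)(C)C)=C/[C@@H]2C[C@H]2CO[Si](c2ccccc2)(c2ccccc2)C(C)(C)C)C[C@H]1C=C | intermediate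
15 | methyl (3R,5Z)-2-[(tert-butyldimethylsilyl)oxy]-3-[(1R,2R)-2-{[(tert-butyldiphenylsilyl)oxy]methyl}cyclopropyl]cyclohepta-1,5-diene-1-carboxylate | CC(C)(C)[Si](c1ccccc1)(c1ccccc1)OC[C@@H]1C[C@H]1[C@H]1C/C=C\CC(C(=O)OC)=C1O[Si](C)(C)C(C)(C)C | intermediate
16 | methyl (3R,5Z)-3-[(1R,2R)-2-{[(tert-butyldiphenylsilyl)oxy]methyl}cyclopropyl]-2-oxocyclohept-5-ene-1-carboxylate (epimers at the ester-bearing carbon, in equilibrium with the enol) | CC(C)(C)[Si](c1ccccc1)(c1ccccc1)OC[C@@H]1C[C@H]1[C@H]1C/C=C\CC(C(=O)OC)C1=O | intermediate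
17 | (2R,4Z)-2-[(1R,2R)-2-{[(tert-butyldiphenylsilyl)oxy]methyl}cyclopropyl]cyclohept-4-en-1-one | CC(C)(C)[Si](c1ccccc1)(c1ccccc1)OC[C@@H]1C[C@H]1[C@H]1C/C=C\CCC1=O | intermediate
18 | (5Z,8R)-8-[(1R,2R)-2-{[(tert-butyldiphenylsilyl)oxy]methyl}cyclopropyl]-3,4,7,8-tetrahydro-2H-oxocin-2-one | CC(C)(C)[Si](c1ccccc1)(c1ccccc1)OC[C@@H]1C[C@H]1[C@H]1C/C=C\CCC(=O)O1 | intermediate
19 | (5Z,8R)-8-[(1R,2R)-2-(hydroxymethyl)cyclopropyl]-3,4,7,8-tetrahydro-2H-oxocin-2-one | OC[C@@H]1C[C@H]1[C@H]1C/C=C\CCC(=O)O1 | intermediate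
20 | (1R,2R)-2-[(2R,4Z)-8-oxo-3,6,7,8-tetrahydro-2H-oxocin-2-yl]cyclopropane-1-carbaldehyde | O=C[C@@H]1C[C@H]1[C@H]1C/C=C\CCC(=O)O1 | intermediate
21 | (3Z,6Z)-nona-3,6-dien-1-ol | CC/C=C\C/C=C\CCO | starting material
22 | (3Z,6Z)-nona-3,6-dienal | CC/C=C\C/C=C\CC=O | intermediate
23 | ethynyltrimethylsilane | C#C[Si](C)(C)C | starting material
24 | ethyl[(trimethylsilyl)ethynyl]zinc | CC[Zn]C#C[Si](C)(C)C | intermediate
25 | (3S,5Z,8Z)-1-(trimethylsilyl)undeca-5,8-dien-1-yn-3-ol | CC/C=C\C/C=C\C[C@H](O)C#C[Si](C)(C)C | intermediate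
26 | (3S,5Z,8Z)-undeca-5,8-dien-1-yn-3-ol | CC/C=C\C/C=C\C[C@H](O)C#C | intermediate
27 | tert-butyldimethyl{[(3S,5Z,8Z)-undeca-5,8-dien-1-yn-3-yl]oxy}silane | CC/C=C\C/C=C\C[C@H](O[Si](C)(C)C(C)(C)C)C#C | intermediate
28 | dicyclohexyl{(1E,3S,5Z,8Z)-3-[(tert-butyldimethylsilyl)oxy]undeca-1,5,8-trien-1-yl}borane | CC/C=C\C/C=C\C[C@H](O[Si](C)(C)C(C)(C)C)/C=C/B(C1CCCCC1)C1CCCCC1 | intermediate
29 | methyl{(1E,3S,5Z,8Z)-3-[(tert-butyldimethylsilyl)oxy]undeca-1,5,8-trien-1-yl}zinc | CC/C=C\C/C=C\C[C@H](O[Si](C)(C)C(C)(C)C)/C=C/[Zn]C | intermediate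
30 | (5Z,8R)-8-{(1R,2R)-2-[(1R,2E,4S,6Z,9Z)-4-[(tert-butyldimethylsilyl)oxy]-1-hydroxydodeca-2,6,9-trien-1-yl]cyclopropyl}-3,4,7,8-tetrahydro-2H-oxocin-2-one | CC/C=C\C/C=C\C[C@H](O[Si](C)(C)C(C)(C)C)/C=C/[C@@H](O)[C@@H]1C[C@H]1[C@H]1C/C=C\CCC(=O)O1 | intermediate
31 | (5Z,8R)-8-{(1R,2R)-2-[(1R,2E,4S,6Z,9Z)-1,4-dihydroxydodeca-2,6,9-trien-1-yl]cyclopropyl}-3,4,7,8-tetrahydro-2H-oxocin-2-one (CNP0319393.3) | CC/C=C\C/C=C\C[C@H](O)/C=C/[C@@H](O)[C@@H]1C[C@H]1[C@H]1C/C=C\CCC(=O)O1 | target

**Step count and risks**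

Total step count: 19. Longest linear sequence: 15 steps (steps 1–13, 18 and 19).

Steps most likely to fail:

1. Step 9. The cyclopropanation may show poor or reversed facial selectivity, which would erode C7, or the carbenoid may be diverted before it meets the diene. The fallback sets out from acid 7 and comes back at ketone 17, building the cycloheptenone by auxiliary-controlled alkylation and ring-closing metathesis. Acid 7 is activated as its pivalic mixed anhydride (pivaloyl chloride, Et3N) and acylates lithiated (R)-4-benzyl-1,3-oxazolidin-2-one to give the N-acyloxazolidinone F1. Evans alkylation (NaHMDS, allyl iodide, THF, −78 °C) forms C6–C7 on the enolate face opposite the benzyl group and should give the 7R pentenoyl imide F2. LiOH/H2O2 removes the auxiliary to give the pentenoic acid F3, which is coupled with N,O-dimethylhydroxylamine (EDC, DMAP) to the Weinreb amide F4. But-3-enylmagnesium bromide then gives the dienone F5, and ring-closing metathesis with the second-generation Grubbs catalyst (CH2Cl2, 40 °C) closes C4=C5 as the ring-enforced Z-olefin and returns 17.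

2. Step 11. Oxygen insertion into the seven-membered ketone may be slow, so that oxidation of the C4=C5 olefin or Lewis-acid damage to the substrate competes. The fallback sets out from ketone 17 and comes back at lactone 18, masking the olefin during a classical peracid oxidation. Br2 (CH2Cl2, −78 °C) adds to C4=C5 to give the trans-dibromo ketone F6 as a diastereomer mixture. Trifluoroperacetic acid buffered with Na2HPO4 effects the Baeyer–Villiger oxidation to the dibromo lactone F7. Zinc dust in AcOH/Et2O then removes both bromines by anti elimination and regenerates the ring Z-olefin, returning 18.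

3. Step 18. Hydroboration may not distinguish the alkyne cleanly from the Z-olefins, and the ligand may fail to override the facial bias of the chiral aldehyde, giving a C11 epimer mixture. The fallback sets out from 27 and 20 and comes back at 30, separating C–C bond formation from the setting of C11. Cp2Zr(H)Cl followed by I2 converts 27 into the (E)-vinyl iodide F8, which is chemoselective for the terminal alkyne. Nozaki–Hiyama–Kishi coupling (CrCl2, NiCl2 cat., DMSO) with 20 gives the allylic alcohol F9 as a C11 epimer mixture. Dess–Martin oxidation gives the enone F10, and Corey–Bakshi–Shibata reduction with 2-methyl-CBS-oxazaborolidine (the antipode that furnishes the required epimer) and catecholborane (toluene, −78 °C), which treats the alkenyl group as the large substituent and does not touch the lactone, should return 30 as the 11R alcohol.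

Further compounds
F1 | step 9 | (4R)-4-benzyl-3-{2-[(1S,2R)-2-{[(tert-butyldiphenylsilyl)oxy]methyl}cyclopropyl]acetyl}-1,3-oxazolidin-2-one | CC(C)(C)[Si](c1ccccc1)(c1ccccc1)OC[C@@H]1C[C@H]1CC(=O)N1[C@H](Cc2ccccc2)COC1=O
F2 | step 9 | (4R)-4-benzyl-3-{(2R)-2-[(1R,2R)-2-{[(tert-butyldiphenylsilyl)oxy]methyl}cyclopropyl]pent-4-enoyl}-1,3-oxazolidin-2-one | CC(C)(C)[Si](c1ccccc1)(c1ccccc1)OC[C@@H]1C[C@H]1[C@@H](CC=C)C(=O)N1[C@H](Cc2ccccc2)COC1=O
F3 | step 9 | (2R)-2-[(1R,2R)-2-{[(tert-butyldiphenylsilyl)oxy]methyl}cyclopropyl]pent-4-enoic acid | CC(C)(C)[Si](c1ccccc1)(c1ccccc1)OC[C@@H]1C[C@H]1[C@@H](CC=C)C(=O)O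
F4 | step 9 | (2R)-2-[(1R,2R)-2-{[(tert-butyldiphenylsilyl)oxy]methyl}cyclopropyl]-N-methoxy-N-methylpent-4-enamide | CC(C)(C)[Si](c1ccccc1)(c1ccccc1)OC[C@@H]1C[C@H]1[C@@H](CC=C)C(=O)N(C)OC
F5 | step 9 | (4R)-4-[(1R,2R)-2-{[(tert-butyldiphenylsilyl)oxy]methyl}cyclopropyl]nona-1,8-dien-5-one | CC(C)(C)[Si](c1ccccc1)(c1ccccc1)OC[C@@H]1C[C@H]1[C@@H](CC=C)C(=O)CCC=C
F6 | step 11 | (2R)-4,5-dibromo-2-[(1R,2R)-2-{[(tert-butyldiphenylsilyl)oxy]methyl}cyclopropyl]cycloheptan-1-one (trans-dibromide, diastereomer mixture) | CC(C)(C)[Si](c1ccccc1)(c1ccccc1)OC[C@@H]1C[C@H]1[C@H]1CC(Br)C(Br)CCC1=O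
F7 | step 11 | (8R)-5,6-dibromo-8-[(1R,2R)-2-{[(tert-butyldiphenylsilyl)oxy]methyl}cyclopropyl]oxocan-2-one (trans-dibromide, diastereomer mixture) | CC(C)(C)[Si](c1ccccc1)(c1ccccc1)OC[C@@H]1C[C@H]1[C@H]1CC(Br)C(Br)CCC(=O)O1
F8 | step 18 | tert-butyl{[(1E,3S,5Z,8Z)-1-iodoundeca-1,5,8-trien-3-yl]oxy}dimethylsilane | CC/C=C\C/C=C\C[C@H](O[Si](C)(C)C(C)(C)C)/C=C/I
F9 | step 18 | (5Z,8R)-8-{(1R,2R)-2-[(2E,4S,6Z,9Z)-4-[(tert-butyldimethylsilyl)oxy]-1-hydroxydodeca-2,6,9-trien-1-yl]cyclopropyl}-3,4,7,8-tetrahydro-2H-oxocin-2-one (both C11 epimers) | CC/C=C\C/C=C\C[C@H](O[Si](C)(C)C(C)(C)C)/C=C/C(O)[C@@H]1C[C@H]1[C@H]1C/C=C\CCC(=O)O1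
F10 | step 18 | (5Z,8R)-8-{(1R,2R)-2-[(2E,4S,6Z,9Z)-4-[(tert-butyldimethylsilyl)oxy]dodeca-2,6,9-trienoyl]cyclopropyl}-3,4,7,8-tetrahydro-2H-oxocin-2-one | CC/C=C\C/C=C\C[C@H](O[Si](C)(C)C(C)(C)C)/C=C/C(=O)[C@@H]1C[C@H]1[C@H]1C/C=C\CCC(=O)O1
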